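**Plan**

Numbering: saturated ring B holds tetralin C1 (carbinol) to C4 (diarylmethine), aromatic ring A holds C4a to C8a, and naphthyl atoms carry primes.
Enabling feature: the only oxygen of ring A sits on C5, next to the fusion carbon C4a. A 2-furyl group supplies C8a, C8, C7, C6 and that oxygen, a terminal alkyne supplies C4a and C5, and the gold furan–yne rearrangement moves the furan oxygen onto the terminal alkyne carbon.
Cuts, in retrosynthetic order: the O-methyl and O-protecting operations; C4a–C8a together with C5–C6 (rings B and A open to a furyl alkynyl chain); C1–C2 (furoyl unit); C4–C4a (alkyne onto an enal); C4–C1' (Heck).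
Forward: the naphthalene piece is brominated, joined to C4–C3–C2 by a Heck reaction, alkynylated at C4 and extended at C2 with the furoyl group. One gold step then closes ring B and after it ring A.
Stereochemistry: C4 comes from the chiral bisphosphine–rhodium catalyst of the conjugate alkynylation and C1 from the chiral ruthenium catalyst of the ketone transfer hydrogenation. Both are set on the open chain under catalyst control, and the cis relation follows from how the two catalysts are paired.

Key step: step 12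

Assumption: the (S)-bisphosphine of step 5 is taken to deliver the alkynyl group to the alkene face that gives the drawn C4 configuration, by analogy with the quadrant model for rhodium 1,4-additions to (E)-acceptors; if a trial on the enal shows the opposite sense, the (R)-ligand is used and nothing else changes.

**Route**

Step 1
Reactants: 1 naphthalene-1,8-diol
Product: 2 8-methoxynaphthalen-1-ol
Conditions: MeI (1.05 equiv), K2CO3 (1.1 equiv), acetone, reflux
Reagents that add atoms: iodomethane, CI
Why: Williamson ether synthesis that should stop at the monoether, because the remaining hydroxyl is hydrogen-bonded to the peri methoxy oxygen and is much harder to deprotonate.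

Step 2
Reactants: 2 8-methoxynaphthalen-1-ol
Product: 3 4-bromo-8-methoxynaphthalen-1-ol
Conditions: NBS (1.0 equiv), MeCN, −20 to 0 °C, dark
Reagents that add atoms: N-bromosuccinimide, O=C1CCC(=O)N1Br
Why: Electrophilic aromatic bromination in which the hydroxyl-bearing ring is the more activated one (OH is the stronger donor and its hydrogen bond ties up a methoxy lone pair), and NBS in MeCN favours the para carbon C4 over the ortho carbon C2.

Step 3
Reactants: 3 4-bromo-8-methoxynaphthalen-1-ol
Product: 4 1-(benzyloxy)-4-bromo-8-methoxynaphthalene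
Conditions: BnBr, K2CO3, DMF, 60 °C
Reagents that add atoms: benzyl bromide, BrCc1ccccc1
Why: Williamson ether synthesis in warm DMF, which overcomes the peri hydrogen bond and installs an ether that tolerates the organometallic, hydride, fluoride and gold steps up to step 14.

Step 4
Reactants: 4 1-(benzyloxy)-4-bromo-8-methoxynaphthalene; 5 acrolein diethyl acetal
Product: 7 (E)-3-[4-(benzyloxy)-5-methoxynaphthalen-1-yl]prop-2-enal, via enal diethyl acetal 6 (not isolated)
Conditions: Pd(OAc)2 (3 mol %), n-Bu4NOAc, K2CO3, KCl, DMF, 90 °C; then 2 M aq HCl, rt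
Reagents that add atoms: water, O
Why: Heck reaction of the aryl bromide with acetal-masked acrolein under ligand-free, acetate-rich conditions, where β-hydride elimination away from the acetal carbon gives the (E)-alkenyl acetal that aqueous acid unmasks to the enal.

Step 5
Reactants: 7 (E)-3-[4-(benzyloxy)-5-methoxynaphthalen-1-yl]prop-2-enal; 8 (triisopropylsilyl)acetylene
Product: 9 (3S)-3-[4-(benzyloxy)-5-methoxynaphthalen-1-yl]-5-(triisopropylsilyl)pent-4-ynal
Conditions: [Rh(OAc)(C2H4)2]2 (2.5 mol %), (S)-DTBM-SEGPHOS (6 mol %), MeOH–1,4-dioxane, 40 °C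
Reagents that add atoms: none
Why: Rhodium-catalysed asymmetric conjugate alkynylation of an enal, in which the alkynylrhodium species held by the bulky bisphosphine inserts one face of the (E)-alkene and so sets C4, while the large silyl group and ligand suppress alkyne dimerisation and 1,2-addition.

Step 6
Reactants: 9 (3S)-3-[4-(benzyloxy)-5-methoxynaphthalen-1-yl]-5-(triisopropylsilyl)pent-4-ynal
Product: 10 (3S)-3-[4-(benzyloxy)-5-methoxynaphthalen-1-yl]-5-(triisopropylsilyl)pent-4-yn-1-ol
Conditions: NaBH4, MeOH–THF, 0 °C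
Reagents that add atoms: none
Why: Borohydride reduction of the aldehyde, which leaves the silylalkyne alone and cannot disturb C4 because that centre is β to the carbonyl group.

Step 7
Reactants: 10 (3S)-3-[4-(benzyloxy)-5-methoxynaphthalen-1-yl]-5-(triisopropylsilyl)pent-4-yn-1-ol
Product: 11 [(3S)-3-[4-(benzyloxy)-5-methoxynaphthalen-1-yl]-5-iodopent-1-yn-1-yl]triisopropylsilane
Conditions: I2, PPh3, imidazole, CH2Cl2, 0 °C to rt
Reagents that add atoms: iodine, II
Why: Appel-type iodination by SN2 displacement of the oxyphosphonium group at the primary carbon C2, two atoms away from the stereocentre.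

Step 8
Reactants: 11 [(3S)-3-[4-(benzyloxy)-5-methoxynaphthalen-1-yl]-5-iodopent-1-yn-1-yl]triisopropylsilane; 12 furan-2-carbonyl chloride
Product: 14 (4S)-4-[4-(benzyloxy)-5-methoxynaphthalen-1-yl]-1-(furan-2-yl)-6-(triisopropylsilyl)hex-5-yn-1-one, via alkylzinc iodide 13 (not isolated)
Conditions: Zn dust, LiCl, THF, 40 °C; then 12, Pd(PPh3)4 (5 mol %), THF, 0 °C to rt
Reagents that add atoms: none
Why: Zinc insertion into the primary iodide followed by Negishi acylation (zerovalent palladium inserts into the acyl chloride, then transmetalation and reductive elimination) forms C1–C2 at the ketone level without over-addition, and the mild organozinc does not touch the acidic propargylic C4–H.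

Step 9
Reactants: 14 (4S)-4-[4-(benzyloxy)-5-methoxynaphthalen-1-yl]-1-(furan-2-yl)-6-(triisopropylsilyl)hex-5-yn-1-one
Product: 15 (1S,4S)-4-[4-(benzyloxy)-5-methoxynaphthalen-1-yl]-1-(furan-2-yl)-6-(triisopropylsilyl)hex-5-yn-1-ol
Conditions: RuCl[(S,S)-TsDPEN](p-cymene) (1 mol %), HCO2H–Et3N (5:2), CH2Cl2, rt
Reagents that add atoms: none
Why: Noyori asymmetric transfer hydrogenation, in which the furyl ring takes the aryl position of the CH/π-organised six-membered transition state, so the (S,S)-catalyst should set C1 as (S) under catalyst control whatever the remote C4 centre.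

Step 10
Reactants: 15 (1S,4S)-4-[4-(benzyloxy)-5-methoxynaphthalen-1-yl]-1-(furan-2-yl)-6-(triisopropylsilyl)hex-5-yn-1-ol
Product: 16 (1S,4R)-4-[4-(benzyloxy)-5-methoxynaphthalen-1-yl]-1-(furan-2-yl)hex-5-yn-1-ol
Conditions: n-Bu4NF, AcOH (1:1), THF, 0 °C to rt
Reagents that add atoms: none
Why: Fluoride protodesilylation of the alkynylsilane, buffered with acetic acid so that the benzylic propargylic C4–H is not removed and alkyne-to-allene isomerisation is avoided (the C4 descriptor changes only because the silyl group is gone).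

Step 11
Reactants: 16 (1S,4R)-4-[4-(benzyloxy)-5-methoxynaphthalen-1-yl]-1-(furan-2-yl)hex-5-yn-1-ol
Product: 17 tert-butyl{[(1S,4R)-4-[4-(benzyloxy)-5-methoxynaphthalen-1-yl]-1-(furan-2-yl)hex-5-yn-1-yl]oxy}dimethylsilane
Conditions: TBSCl, imidazole, DMF, rt
Reagents that add atoms: tert-butyldimethylsilyl chloride, CC(C)(C)[Si](C)(C)Cl
Why: Imidazole-promoted silylation of the secondary alcohol, which masks a hydroxyl that would otherwise add to the gold-activated alkyne by 6-exo hydroalkoxylation.

Step 12
Reactants: 17 tert-butyl{[(1S,4R)-4-[4-(benzyloxy)-5-methoxynaphthalen-1-yl]-1-(furan-2-yl)hex-5-yn-1-yl]oxy}dimethylsilane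
Product: 20 cis-(1S,4S)-4-[4-(benzyloxy)-5-methoxynaphthalen-1-yl]-1-(tert-butyldimethylsilyloxy)tetralin-5-ol, via oxepine 18 (not isolated), via arene oxide 19 (not isolated)
Conditions: (Ph3P)AuNTf2 (5 mol %), CH2Cl2 (0.02 M), rt
Reagents that add atoms: none
Why: Cationic monovalent gold binds the terminal alkyne and the furan C8a=C8 bond attacks the internal carbon C4a, which closes ring B in a 6-exo-dig mode (bond C4a–C8a) and leaves a catalyst-bound cyclopropyl carbene with its carbene centre on C5. Rupture of the C4a–C8 cyclopropane bond and of the furan O–C8a bond unfolds this species to a (Z)-dienal carbene, whose aldehyde oxygen on C6 adds to C5 and releases gold to give oxepine 18. Ring A is closed by disrotatory 6π electrocyclisation of 18 to arene oxide 19 (bond C5–C6), and 19 opens with the oxygen kept on C5 and loses the C5 proton to give the phenol. The closest known reaction type is the gold-catalysed furan–yne phenol synthesis (Hashmi phenol synthesis), which is established for terminal alkynes, for carbon tethers and for a six-membered second ring. No stereocentre is made, because the bonds at C1 and C4 take no part, so the configurations set in steps 5 and 9 and hence the cis relation should pass unchanged into 20. Two selectivities are needed: the furan must react before the methoxy-activated peri carbon C8' (6-endo hydroarylation), which the Markovnikov bias of a terminal alkyne for attack at C4a and the greater π-nucleophilicity of the furan should secure, and the oxide must open toward C5, which is favoured because the resulting cation rests on alkyl-substituted C4a whereas the alternative would rest on C8a next to the electron-withdrawing C1–O carbon.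

Step 13
Reactants: 20 cis-(1S,4S)-4-[4-(benzyloxy)-5-methoxynaphthalen-1-yl]-1-(tert-butyldimethylsilyloxy)tetralin-5-ol
Product: 21 cis-(1S,4S)-4-[4-(benzyloxy)-5-methoxynaphthalen-1-yl]-1-(tert-butyldimethylsilyloxy)-5-methoxytetralin
Conditions: MeI, K2CO3, DMF, rt
Reagents that add atoms: iodomethane, CI
Why: Williamson ether synthesis on the only free phenol, under conditions that a secondary alkyl silyl ether and an aryl benzyl ether both withstand.

Step 14
Reactants: 21 cis-(1S,4S)-4-[4-(benzyloxy)-5-methoxynaphthalen-1-yl]-1-(tert-butyldimethylsilyloxy)-5-methoxytetralin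
Product: 22 4-[(1S,4S)-4-(tert-butyldimethylsilyloxy)-8-methoxy-1,2,3,4-tetrahydronaphthalen-1-yl]-8-methoxynaphthalen-1-ol
Conditions: H2 (1 atm), 10% Pd/C, EtOAc, rt
Reagents that add atoms: none
Why: Catalytic hydrogenolysis of the aryl benzyl ether, which in neutral EtOAc at one atmosphere should be much faster than cleavage of the hindered, silyl-capped secondary benzylic C1–O bond or of the C4–aryl bonds.

Step 15
Reactants: 22 4-[(1S,4S)-4-(tert-butyldimethylsilyloxy)-8-methoxy-1,2,3,4-tetrahydronaphthalen-1-yl]-8-methoxynaphthalen-1-ol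
Product: 23 (1S,4S)-4-(4-hydroxy-5-methoxynaphthalen-1-yl)-5-methoxy-1,2,3,4-tetrahydronaphthalen-1-ol
Conditions: n-Bu4NF, AcOH (1:1), THF, rt
Reagents that add atoms: none
Why: Fluoride cleavage of the silyl ether breaks only the Si–O bond, so C1 keeps its configuration, and the buffer keeps the air-sensitive naphthol protonated.

**Compound list**

1 | naphthalene-1,8-diol | Oc1cccc2cccc(O)c12 | starting material
2 | 8-methoxynaphthalen-1-ol | COc1cccc2cccc(O)c12 | intermediate
3 | 4-bromo-8-methoxynaphthalen-1-ol | COc1cccc2c(Br)ccc(O)c12 | intermediate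
4 | 1-(benzyloxy)-4-bromo-8-methoxynaphthalene | COc1cccc2c(Br)ccc(OCc3ccccc3)c12 | intermediate
5 | acrolein diethyl acetal (3,3-diethoxyprop-1-ene) | C=CC(OCC)OCC | starting material
6 | enal diethyl acetal, (E)-1-(benzyloxy)-4-(3,3-diethoxyprop-1-en-1-yl)-8-methoxynaphthalene | CCOC(OCC)/C=C/c1ccc(OCc2ccccc2)c2c(OC)cccc12 | intermediate
7 | (E)-3-[4-(benzyloxy)-5-methoxynaphthalen-1-yl]prop-2-enal | O=C/C=C/c1ccc(OCc2ccccc2)c2c(OC)cccc12 | intermediate
8 | (triisopropylsilyl)acetylene | C#C[Si](C(C)C)(C(C)C)C(C)C | starting material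
9 | (3S)-3-[4-(benzyloxy)-5-methoxynaphthalen-1-yl]-5-(triisopropylsilyl)pent-4-ynal | CC(C)[Si](C(C)C)(C(C)C)C#C[C@H](c1ccc(OCc2ccccc2)c2c(OC)cccc12)CC=O | intermediate
10 | (3S)-3-[4-(benzyloxy)-5-methoxynaphthalen-1-yl]-5-(triisopropylsilyl)pent-4-yn-1-ol | CC(C)[Si](C(C)C)(C(C)C)C#C[C@H](c1ccc(OCc2ccccc2)c2c(OC)cccc12)CCO | intermediate
11 | [(3S)-3-[4-(benzyloxy)-5-methoxynaphthalen-1-yl]-5-iodopent-1-yn-1-yl]triisopropylsilane | CC(C)[Si](C(C)C)(C(C)C)C#C[C@H](c1ccc(OCc2ccccc2)c2c(OC)cccc12)CCI | intermediate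
12 | furan-2-carbonyl chloride | O=C(Cl)c1ccco1 | starting material
13 | alkylzinc iodide from 11 | CC(C)[Si](C(C)C)(C(C)C)C#C[C@H](c1ccc(OCc2ccccc2)c2c(OC)cccc12)CC[Zn]I | intermediate
14 | (4S)-4-[4-(benzyloxy)-5-methoxynaphthalen-1-yl]-1-(furan-2-yl)-6-(triisopropylsilyl)hex-5-yn-1-one | CC(C)[Si](C(C)C)(C(C)C)C#C[C@H](c1ccc(OCc2ccccc2)c2c(OC)cccc12)CCC(=O)c1ccco1 | intermediate
15 | (1S,4S)-4-[4-(benzyloxy)-5-methoxynaphthalen-1-yl]-1-(furan-2-yl)-6-(triisopropylsilyl)hex-5-yn-1-ol | CC(C)[Si](C(C)C)(C(C)C)C#C[C@H](c1ccc(OCc2ccccc2)c2c(OC)cccc12)CC[C@H](O)c1ccco1 | intermediate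
16 | (1S,4R)-4-[4-(benzyloxy)-5-methoxynaphthalen-1-yl]-1-(furan-2-yl)hex-5-yn-1-ol | C#C[C@H](c1ccc(OCc2ccccc2)c2c(OC)cccc12)CC[C@H](O)c1ccco1 | intermediate
17 | tert-butyl{[(1S,4R)-4-[4-(benzyloxy)-5-methoxynaphthalen-1-yl]-1-(furan-2-yl)hex-5-yn-1-yl]oxy}dimethylsilane | C#C[C@H](c1ccc(OCc2ccccc2)c2c(OC)cccc12)CC[C@H](O[Si](C)(C)C(C)(C)C)c1ccco1 | intermediate
18 | oxepine fused to ring B at C4a–C8a (O between C5 and C6; C1 and C4 as in 17) | O1C=CC=C2C(=C1)[C@H](c1ccc(OCc3ccccc3)c3c(OC)cccc13)CC[C@@H]2O[Si](C)(C)C(C)(C)C | intermediate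
19 | C5–C6 arene oxide, valence tautomer of 18 (oxide on either face, transient) | O1C2C=CC3=C(C12)[C@H](c1ccc(OCc2ccccc2)c2c(OC)cccc12)CC[C@@H]3O[Si](C)(C)C(C)(C)C | intermediate
20 | cis-(1S,4S)-4-[4-(benzyloxy)-5-methoxynaphthalen-1-yl]-1-(tert-butyldimethylsilyloxy)tetralin-5-ol | Oc1cccc2c1[C@H](c1ccc(OCc3ccccc3)c3c(OC)cccc13)CC[C@@H]2O[Si](C)(C)C(C)(C)C | intermediate
21 | cis-(1S,4S)-4-[4-(benzyloxy)-5-methoxynaphthalen-1-yl]-1-(tert-butyldimethylsilyloxy)-5-methoxytetralin | COc1cccc2c1[C@H](c1ccc(OCc3ccccc3)c3c(OC)cccc13)CC[C@@H]2O[Si](C)(C)C(C)(C)C | intermediate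
22 | 4-[(1S,4S)-4-(tert-butyldimethylsilyloxy)-8-methoxy-1,2,3,4-tetrahydronaphthalen-1-yl]-8-methoxynaphthalen-1-ol | COc1cccc2c1[C@H](c1ccc(O)c3c(OC)cccc13)CC[C@@H]2O[Si](C)(C)C(C)(C)C | intermediate
23 | (1S,4S)-4-(4-hydroxy-5-methoxynaphthalen-1-yl)-5-methoxy-1,2,3,4-tetrahydronaphthalen-1-ol | COc1cccc2c1[C@H](c1ccc(O)c3c(OC)cccc13)CC[C@@H]2O | target

**Step count**

Total step count: 15. Longest linear sequence: 15 (from 1).

**Steps most likely to fail**

First risk, step 12. The gold-activated alkyne may be intercepted by the peri carbon C8' of the electron-rich naphthalene (hydroarylation) before the flexible four-carbon tether brings the furan into reach.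

- The fallback keeps the furan–yne closure but makes the competing arene electron-poorer. It sets out from ketone 14, whose acylfuran tolerates a Lewis acid.
- BCl3 with pentamethylbenzene (CH2Cl2, −78 °C) should remove the benzyl group to give the naphthol ketone F1.
- PivCl, Et3N and DMAP should then give the pivalate ketone F2, in which the C4' oxygen no longer feeds electron density across the ring junction to C8'.
- Transfer hydrogenation as in step 9 should give the pivalate carbinol F3, buffered fluoride the pivalate terminal alkyne F4, and silylation the pivalate furan–yne F5.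
- (Ph3P)AuNTf2 should carry F5 through the pivalate oxepine F6 and the pivalate arene oxide F7 to the pivalate tetralinol F8.
- MeI with K2CO3 should give the pivalate methyl ether F9.
- i-Bu2AlH (CH2Cl2, −78 °C) then cleaves the aryl ester, and the sequence comes back to the route at 22, so step 14 is not needed.

Second risk, step 5. The hindered β-(1-naphthyl) enal may insert into the alkynyl–rhodium bond too slowly, so that alkyne oligomerisation or poor facial selectivity takes over.

- The fallback replaces conjugate addition by allylic substitution. It sets out from bromide 4.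
- n-BuLi (THF, −78 °C) should give the aryllithium F10, which acrolein traps as the racemic allylic alcohol F11.
- Alkyne 8 is converted with n-BuLi, B(OMe)3 and KHF2 into the potassium alkynyltrifluoroborate F12.
- Iridium-catalysed enantioconvergent allylic alkynylation should join F11 and F12 to the branched 1,4-enyne F13, with C4 set by the ligand. The conditions are [Ir(cod)Cl]2, the BINOL-derived dibenz[b,f]azepinyl phosphoramidite–olefin ligand in the antipode that leads to the (S)-enyne, KHF2, CF3CO2H and 1,4-dioxane.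
- 9-BBN should add to the terminal alkene only, giving the B-alkyl borane F14.
- NaOH/H2O2 oxidises F14 to alcohol 10, where the sequence comes back to the route. Steps 4 to 6 are bypassed.

Third risk, step 2. Bromine may attack ortho to the hydroxyl group or on the methoxy ring, a second bromination may follow, or the naphthol may be oxidised.

- The fallback differentiates the two rings with an ester. It sets out from diol 1.
- BnBr (one equivalent) with K2CO3 should give the monobenzyl ether F15.
- Ac2O in pyridine should give the benzyloxy acetate F16, whose acetoxy ring is deactivated.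
- NBS in MeCN should then brominate para to the benzyloxy group to give the bromo acetate F17.
- K2CO3 in MeOH should free the bromonaphthol F18.
- MeI with K2CO3 gives 4, where the sequence comes back to the route. Steps 1 to 3 are bypassed.

Further compounds
F1 | step 12 | naphthol ketone, (4S)-1-(furan-2-yl)-4-(4-hydroxy-5-methoxynaphthalen-1-yl)-6-(triisopropylsilyl)hex-5-yn-1-one | CC(C)[Si](C(C)C)(C(C)C)C#C[C@H](c1ccc(O)c2c(OC)cccc12)CCC(=O)c1ccco1
F2 | step 12 | pivalate ketone, 4-[(3S)-6-(furan-2-yl)-6-oxo-1-(triisopropylsilyl)hex-1-yn-3-yl]-8-methoxynaphthalen-1-yl pivalate | CC(C)[Si](C(C)C)(C(C)C)C#C[C@H](c1ccc(OC(=O)C(C)(C)C)c2c(OC)cccc12)CCC(=O)c1ccco1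
F3 | step 12 | pivalate carbinol, 4-[(3S,6S)-6-(furan-2-yl)-6-hydroxy-1-(triisopropylsilyl)hex-1-yn-3-yl]-8-methoxynaphthalen-1-yl pivalate | CC(C)[Si](C(C)C)(C(C)C)C#C[C@H](c1ccc(OC(=O)C(C)(C)C)c2c(OC)cccc12)CC[C@H](O)c1ccco1
F4 | step 12 | pivalate terminal alkyne, 4-[(3R,6S)-6-(furan-2-yl)-6-hydroxyhex-1-yn-3-yl]-8-methoxynaphthalen-1-yl pivalate | C#C[C@H](c1ccc(OC(=O)C(C)(C)C)c2c(OC)cccc12)CC[C@H](O)c1ccco1
F5 | step 12 | pivalate furan–yne, 4-[(3R,6S)-6-(tert-butyldimethylsilyloxy)-6-(furan-2-yl)hex-1-yn-3-yl]-8-methoxynaphthalen-1-yl pivalate | C#C[C@H](c1ccc(OC(=O)C(C)(C)C)c2c(OC)cccc12)CC[C@H](O[Si](C)(C)C(C)(C)C)c1ccco1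
F6 | step 12 | pivalate oxepine (pivalate analogue of 18) | O1C=CC=C2C(=C1)[C@H](c1ccc(OC(=O)C(C)(C)C)c3c(OC)cccc13)CC[C@@H]2O[Si](C)(C)C(C)(C)C
F7 | step 12 | pivalate arene oxide (pivalate analogue of 19, oxide on either face) | O1C2C=CC3=C(C12)[C@H](c1ccc(OC(=O)C(C)(C)C)c2c(OC)cccc12)CC[C@@H]3O[Si](C)(C)C(C)(C)C
F8 | step 12 | pivalate tetralinol, 4-[(1S,4S)-4-(tert-butyldimethylsilyloxy)-8-hydroxy-1,2,3,4-tetrahydronaphthalen-1-yl]-8-methoxynaphthalen-1-yl pivalate | Oc1cccc2c1[C@H](c1ccc(OC(=O)C(C)(C)C)c3c(OC)cccc13)CC[C@@H]2O[Si](C)(C)C(C)(C)C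
F9 | step 12 | pivalate methyl ether, 4-[(1S,4S)-4-(tert-butyldimethylsilyloxy)-8-methoxy-1,2,3,4-tetrahydronaphthalen-1-yl]-8-methoxynaphthalen-1-yl pivalate | COc1cccc2c1[C@H](c1ccc(OC(=O)C(C)(C)C)c3c(OC)cccc13)CC[C@@H]2O[Si](C)(C)C(C)(C)C
F10 | step 5 | aryllithium, [4-(benzyloxy)-5-methoxynaphthalen-1-yl]lithium | [Li]c1ccc(OCc2ccccc2)c2c(OC)cccc12
F11 | step 5 | racemic allylic alcohol, 1-[4-(benzyloxy)-5-methoxynaphthalen-1-yl]prop-2-en-1-ol | C=CC(O)c1ccc(OCc2ccccc2)c2c(OC)cccc12
F12 | step 5 | potassium alkynyltrifluoroborate, potassium trifluoro[(triisopropylsilyl)ethynyl]borate | [K+].F[B-](F)(F)C#C[Si](C(C)C)(C(C)C)C(C)C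
F13 | step 5 | branched 1,4-enyne, [(3S)-3-[4-(benzyloxy)-5-methoxynaphthalen-1-yl]pent-4-en-1-yn-1-yl]triisopropylsilane | CC(C)[Si](C(C)C)(C(C)C)C#C[C@H](c1ccc(OCc2ccccc2)c2c(OC)cccc12)C=C
F14 | step 5 | B-alkyl borane, 9-[(3S)-3-[4-(benzyloxy)-5-methoxynaphthalen-1-yl]-5-(triisopropylsilyl)pent-4-yn-1-yl]-9-borabicyclo[3.3.1]nonane | CC(C)[Si](C(C)C)(C(C)C)C#C[C@H](c1ccc(OCc2ccccc2)c2c(OC)cccc12)CCB1C2CCCC1CCC2
F15 | step 2 | monobenzyl ether, 8-(benzyloxy)naphthalen-1-ol | Oc1cccc2cccc(OCc3ccccc3)c12
F16 | step 2 | benzyloxy acetate, 8-(benzyloxy)naphthalen-1-yl acetate | CC(=O)Oc1cccc2cccc(OCc3ccccc3)c12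
F17 | step 2 | bromo acetate, 8-(benzyloxy)-5-bromonaphthalen-1-yl acetate | CC(=O)Oc1cccc2c(Br)ccc(OCc3ccccc3)c12
F18 | step 2 | bromonaphthol, 8-(benzyloxy)-5-bromonaphthalen-1-ol | Oc1cccc2c(Br)ccc(OCc3ccccc3)c12
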